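Should the next run be read at 30 h, and at which temperature should it go?

| setting | midnight | dusk |
|---|---|---|
| acidic substrate | 0.18 M | 0.18 M |
| free base | 0.108 M | 0.108 M |
| electrophile | 0.180 M | 0.180 M |
| capture agent | 0.180 M | 0.180 M |
| temperature | 110 °C | 90 °C |
| time | 30 h | 30 h |

    acidic substrate + anion → side product A (k1 = 3.9 × 10⁻⁵ L mol⁻¹ s⁻¹, Ea1 = 104 kJ mol⁻¹)
    anion + capture agent → trapped intermediate (k2 = 4.6 × 10⁻⁵ L mol⁻¹ s⁻¹, Ea2 = 97.0 kJ mol⁻¹)
    acidic substrate + free base ⇌ protonated base + anion, settled at all times (K3 = 120, ΔH3 = −26.0 kJ mol⁻¹)
    electrophile + anion → target (k4 = 8.8 × 10⁻⁴ L mol⁻¹ s⁻¹, Ea4 = 61.0 kJ mol⁻¹)
    anion → side product B (k5 = 4.4 × 10⁻⁵ s⁻¹, Ea5 = 114 kJ mol⁻¹)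
    (constants at 90 °C)

* the flask that comes out highest in amount of target, in percent of the acidic substrate charged, or "all alike" when all lie within 1.5 percentage points (midnight / dusk / all alike)
* target at the end, in percent of the acidic substrate charged, midnight
* target at the end, in percent of the acidic substrate charged, dusk

- percentages count the acidic substrate that a species holds: one side product A counts as two
- all constants are for 90 °C and move with temperature by the activation energies and enthalpies

The free base, 0.108 M, is less than the acidic substrate, 0.18 M, and the balance constant of 120 lies far towards the anion. So the free base is the limiting reagent, and the anion made comes to about 60.0% of the substrate charged. What I need is where that anion goes.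

Each anion leaves by the target step or by a loss: decay, capture, or attack on leftover substrate. When I divide the one rate by the other, time and the anion itself drop out. The share going to target is then electrophile over electrophile plus a single amount. That amount is the sum of the loss rates per anion divided by the target rate constant, which is the electrophile concentration at which target and losses draw level: the tie amount, 0.0626 M at dusk. I hold the capture agent at its charge and the substrate at what the free base leaves.

At midnight the tie amount is larger, 0.149 M, because heating speeds decay by a factor of 7.2 and the target step by a factor of 2.9.

Electrophile falls as target forms, so I average the share at the start and at the end. At dusk it starts at 74.2%; reckoned with that start share, 0.0999 M of electrophile is left, so the share ends at 61.5%, which gives 40.7% of target. At midnight it starts at 54.7%; reckoned the same way, 0.121 M of electrophile is left, so the share ends at 44.8%, which gives 29.8% of target.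

Even at that end electrophile, an anion at dusk lasts about 1.94 h, far shorter than 30 h. So I keep the cooler temperature, where my reckoned target is higher, and leave the reading time as it is.

The forecast names dusk, with 30.3% (28.5% to 32%) at midnight and 41.5% (39.5% to 43%) at dusk, and says: “Heating favours the high-activation-energy losses”. My two figures stand a little lower than its own.

The flasks give 30.2% of target at midnight and 41.4% at dusk, so dusk comes out highest, and dusk read at 300 h still shows 41.4%. The neighbour of dusk charged with 0.45 M of electrophile has the same tie amount, 0.0626 M. Its share starts at 87.8%; with 0.355 M of electrophile reckoned left, it ends at 85.0%, which reckons to 51.8% of target. That flask gives 51.9% of target, with side product B at 6.47%.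

The rate constants are those of an exercise.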